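The earlier runs and the new flask were generated by integration with constants of no real substance, noise included.

**Time first.** Over 3.00 d the midnight run shows two speeds: D climbs within 0.208 d, then sinks slowly.

in all of them: J 0.10 M

| charge | X | L | remark | time |
|---|---|---|---|---|
| midnight | 0.095 M | 0.70 M | run made earlier |  |
| autumn | 0.095 M | 1.1 M | run made earlier |  |
| winter | 0.14 M | 0.50 M | run made earlier |  |
| flask | 0.0950 M | 0.500 M |  | 3.0 d |

| run | time / d | D / % |
|---|---|---|
| midnight | 0.104 | 14 |
| midnight | 0.208 | 19 |
| midnight | 0.417 | 18 |
| midnight | 0.833 | 20 |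
| midnight | 1.67 | 15 |
| midnight | 3.00 | 13 |
| autumn | 0.104 | 14 |
| autumn | 0.208 | 21 |
| autumn | 0.417 | 18 |
| autumn | 0.833 | 15 |
| autumn | 1.67 | 13 |
| autumn | 3.00 | 13 |
| winter | 0.104 | 16 |
| winter | 0.250 | 29 |
| winter | 0.625 | 26 |
| winter | 1.25 | 26 |
| winter | 3.00 | 17 |

(standard deviation of a reading: 2 percentage points)



* time, not beyond 3.0 d, at which the flask holds most D
* the amount of D, in percent of the J charged, at that time
* the first time at which D reaches 15%, in the same percent, in d

**Early balance.** The climb is far shorter than the sinking, so I assume that one J and one X join reversibly to D and come to terms early, a fast pre-equilibrium. From the winter reading of 29% at 0.250 d I get 3.68 M⁻¹. That is the early balance: [D] at the crest over the product of [J] and [X], each reckoned as its charge less D, so that any X gone another way still counts in [X]. It is an apparent equilibrium constant, and a reading with its scatter.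

**Beside midnight.** The flask looks nearly like the midnight run, with the same J and X, but 0.500 M of L against 0.70 M. The early balance on the flask's charges gives me a crest of 21.3%. Midnight reads 14% at 0.104 d, so I put the amount asked for just after that time. The autumn run, with more L, reads 15% at 0.833 d, where midnight still reads 20%. So L seems to hasten the sinking, and I expect the flask, with less L than midnight, to hold its crest past 0.208 d. Midnight and autumn both read 13% at 3.00 d in spite of their different L, so I expect the flask to end near that too.

**The forecast.** The forecast gives 20.5% at 0.3 d, with the amount asked for reached at 0.115 d, on the ground that “decay is slower, so the maximum comes at about 0.3 d”, and my crest stands higher than its own.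

**The result.** The flask holds most D at 0.428 d, namely 21.1%, and reaches the amount asked for at 0.130 d.

    J + X ⇌ D (K = 5.50 M⁻¹, k = 0.0140 M⁻¹ min⁻¹)
    L + X ⇌ G (K = 1.40 M⁻¹, k = 0.00110 M⁻¹ min⁻¹)
    X → E (k = 2.20 × 10⁻⁴ min⁻¹)
    2 J → Q (k = 1.70 × 10⁻⁵ M⁻¹ min⁻¹)

**Balance again.** By the same definition the flask's crest gives 3.63 M⁻¹, and the neighbouring flask with 0.25 M of J, cresting at 16.5%, gives 3.66 M⁻¹, against 3.68 M⁻¹ from winter. In the flask, the relaxation half-life of J + X and D by the turning of J + X into D alone, both ways together, is 0.117 d at 3.00 d, short against the 3.0 d allowed. By then X has fallen to 27.5% of its charge, and D stands at 12.9%.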